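## Retrosynthetic overview

1. Enone C=C: Claisen–Schmidt disconnection to the 8‑acetyl‑(3S)‑chromanol and 4‑hydroxybenzaldehyde; ring B arrives last.
2. Pyran ring, O1–C2 bond: cyclodehydration of an ortho‑(2,3‑dihydroxy‑3‑methylbutyl)phenol, in which only the achiral tertiary carbinol reacts.
3. C4–C4a bond (key bond): visible‑light decarboxylative C(sp3)–C(sp2) coupling (NiCl2(dme)/dtbbpy with Ir[dF(CF3)ppy]2(dtbbpy)PF6) of 3‑bromo‑2‑hydroxy‑4‑methoxyacetophenone with the carboxylate of (3S)‑3,4‑dihydroxy‑4‑methylpentanoic acid.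
4. Fragments: the bromide from symmetric 2‑bromo‑1,3‑dimethoxybenzene (Friedel–Crafts acetylation, chelation‑controlled demethylation); the carboxylate, stored as its γ‑lactone, from the acetonide of L‑malic acid and MeMgBr. The only stereocenter is bought.
5. Ring order: ring A bought, pyran ring closed in step 4, ring B attached in step 5.

Assumption: the acetonide of L‑malic acid, 2‑[(4S)‑2,2‑dimethyl‑5‑oxo‑1,3‑dioxolan‑4‑yl]acetic acid, is bought as such (catalogue compound, made from L‑malic acid and 2,2‑dimethoxypropane).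

dtbbpy = 4,4′‑di‑tert‑butyl‑2,2′‑bipyridine.

## Route

Step 1
Reactants: 1 2-bromo-1,3-dimethoxybenzene
Product: 3 1-(3-bromo-2-hydroxy-4-methoxyphenyl)ethanone, via 1-(3-bromo-2,4-dimethoxyphenyl)ethanone 2 (not isolated)
Conditions: AcCl (1.2 equiv), AlCl3 (3 equiv), CH2Cl2, 0 °C then 40 °C; ice-cold 1 M HCl
Reagents that add atoms: acetyl chloride, CC(=O)Cl
Why: Friedel–Crafts acylation, in which the two activated ring positions of 1 are equivalent by symmetry so only 2 can form, followed by chelation-controlled O-demethylation in which AlCl3 cleaves only the methyl ether next to the new ketone; no stereocenter is involved.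

Step 2
Reactants: 4 2-[(4S)-2,2-dimethyl-5-oxo-1,3-dioxolan-4-yl]acetic acid
Product: 6 (4S)-4-hydroxy-5,5-dimethyloxolan-2-one, via (3S)-3,4-dihydroxy-4-methylpentanoic acid 5 (not isolated)
Conditions: MeMgBr (5 equiv), THF, −20 °C to 25 °C; then 2 M HCl to pH 1, 25 °C
Reagents that add atoms: methylmagnesium bromide, C[Mg]Br
Why: Grignard addition, in which the acid is first deprotonated to the inert carboxylate, MeMgBr then adds twice to the dioxolanone carbonyl (the expelled acetone is taken up as tert-butoxide), and acid work-up gives 5, which lactonises through its tertiary hydroxyl; the C–O bond of the L-malic acid stereocenter is never broken, so (S) is retained.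

Step 3
Reactants: 3 1-(3-bromo-2-hydroxy-4-methoxyphenyl)ethanone; 6 (4S)-4-hydroxy-5,5-dimethyloxolan-2-one
Product: 8 1-[3-[(2S)-2,3-dihydroxy-3-methylbutyl]-2-hydroxy-4-methoxyphenyl]ethanone, via cesium (3S)-3,4-dihydroxy-4-methylpentanoate 7 (not isolated)
Conditions: 6 (1.5 equiv), CsOH·H2O (1.5 equiv), MeOH–H2O, 25 °C, evaporate to dryness; then 3 (1.0 equiv), NiCl2(dme) (10 mol %), dtbbpy (15 mol %), Ir[dF(CF3)ppy]2(dtbbpy)PF6 (2 mol %), degassed DMSO, hν (450 nm LEDs), 25 °C
Reagents that add atoms: cesium hydroxide, [Cs+].[OH-] (its cesium and oxygen are carried in 7 only and leave as CsBr and CO2; neither remains in 8)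
Why: Proposed new method: a visible-light decarboxylative C(sp3)–C(sp2) coupling in which γ-lactone 6 is the latent acid (opened to 7, so no further base is present and the ketone-chelated phenol of 3 stays protonated) and the electrophile is an aryl bromide flanked by OH and OMe; the excited Ir[dF(CF3)ppy]2(dtbbpy)PF6 oxidises carboxylate 7, loss of CO2 gives the small primary radical •CH2–CH(OH)–C(CH3)2OH, this is trapped by the (dtbbpy)Ni(aryl)Br complex formed from 3 and zerovalent nickel, and reductive elimination from trivalent nickel forms the C4–C4a bond, the radical site being one carbon away from the carbinol so that the (S) centre bought with L-malic acid is not touched; closest known reaction type: metallaphotoredox decarboxylative arylation of aliphatic carboxylic acids with aryl bromides (the same NiCl2(dme)/dtbbpy and Ir[dF(CF3)ppy]2(dtbbpy)PF6 pair), not yet shown for a lactone-masked 3,4-dihydroxy acid or for a 2,6-dioxygenated bromophenol.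

Step 4
Reactants: 8 1-[3-[(2S)-2,3-dihydroxy-3-methylbutyl]-2-hydroxy-4-methoxyphenyl]ethanone
Product: 9 1-[(3S)-3-hydroxy-5-methoxy-2,2-dimethyl-3,4-dihydro-2H-chromen-8-yl]ethanone
Conditions: p-TsOH·H2O (10 mol %), toluene, 60 °C
Reagents that add atoms: none
Why: Acid-catalysed cyclodehydration (SN1 etherification), in which only the tertiary carbinol ionises and the ortho phenol traps the cation in a six-membered ring, so the secondary C–O bond and its (S) configuration stay untouched and no five-membered ether can form.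

Step 5
Reactants: 9 1-[(3S)-3-hydroxy-5-methoxy-2,2-dimethyl-3,4-dihydro-2H-chromen-8-yl]ethanone; 10 4-hydroxybenzaldehyde
Product: 12 (2E)-1-[(3S)-3-hydroxy-5-methoxy-2,2-dimethyl-3,4-dihydro-2H-chromen-8-yl]-3-(4-hydroxyphenyl)prop-2-en-1-one, via β-hydroxy ketone aldol adduct 11 (not isolated)
Conditions: KOH (6 equiv, 50 % aq.), EtOH, 25 °C; then 1 M HCl to pH 3
Reagents that add atoms: none
Why: Claisen–Schmidt (crossed aldol) condensation, in which the methyl ketone enolate of 9 adds to aldehyde 10 and E1cB loss of water from 11 gives the conjugated (E)-enone; the 2′-oxygen is already etherified so no flavanone can form, and the C3 carbinol is not affected.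

## Compound list

1 | 2-bromo-1,3-dimethoxybenzene | COc1cccc(OC)c1Br | starting material
2 | 1-(3-bromo-2,4-dimethoxyphenyl)ethanone (forms in the flask in step 1) | CC(=O)c1ccc(OC)c(Br)c1OC | intermediate
3 | 1-(3-bromo-2-hydroxy-4-methoxyphenyl)ethanone | CC(=O)c1ccc(OC)c(Br)c1O | intermediate
4 | 2-[(4S)-2,2-dimethyl-5-oxo-1,3-dioxolan-4-yl]acetic acid (acetonide of L-malic acid) | CC1(C)O[C@@H](CC(=O)O)C(=O)O1 | starting material
5 | (3S)-3,4-dihydroxy-4-methylpentanoic acid (forms in the flask in step 2) | OC(=O)C[C@H](O)C(C)(C)O | intermediate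
6 | (4S)-4-hydroxy-5,5-dimethyloxolan-2-one | O=C1C[C@H](O)C(C)(C)O1 | intermediate
7 | cesium (3S)-3,4-dihydroxy-4-methylpentanoate (forms in the flask in step 3) | [Cs+].[O-]C(=O)C[C@H](O)C(C)(C)O | intermediate
8 | 1-[3-[(2S)-2,3-dihydroxy-3-methylbutyl]-2-hydroxy-4-methoxyphenyl]ethanone | CC(=O)c1ccc(OC)c(C[C@H](O)C(C)(C)O)c1O | intermediate
9 | 1-[(3S)-3-hydroxy-5-methoxy-2,2-dimethyl-3,4-dihydro-2H-chromen-8-yl]ethanone | COc1ccc(C(C)=O)c2c1C[C@H](O)C(C)(C)O2 | intermediate
10 | 4-hydroxybenzaldehyde | O=Cc1ccc(O)cc1 | starting material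
11 | 3-hydroxy-1-[(3S)-3-hydroxy-5-methoxy-2,2-dimethyl-3,4-dihydro-2H-chromen-8-yl]-3-(4-hydroxyphenyl)propan-1-one (both epimers at the new carbinol carbon; forms in the flask in step 5) | COc1ccc(C(=O)CC(O)c2ccc(O)cc2)c2c1C[C@H](O)C(C)(C)O2 | intermediate
12 | (2E)-1-[(3S)-3-hydroxy-5-methoxy-2,2-dimethyl-3,4-dihydro-2H-chromen-8-yl]-3-(4-hydroxyphenyl)prop-2-en-1-one | COc1ccc(C(=O)/C=C/c2ccc(O)cc2)c2c1C[C@H](O)C(C)(C)O2 | target

## Step count and risks

Total steps: 5. Longest linear sequence: 4 (steps 1, 3, 4, 5 or steps 2, 3, 4, 5).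

Steps most likely to fail:

**Step 3 (the proposed coupling).** The bromide is di-ortho-substituted, so capture of the radical and reductive elimination may be slow; hydrodebromination to 2-hydroxy-4-methoxyacetophenone and interference by the free phenol are the likely side paths. The fallback uses known chemistry, a polar epoxide-opening route that sets out from 1 and comes back at 8. Bromine–lithium exchange of 1 (n-BuLi, THF, −78 °C), conversion to the cuprate Ar2CuLi with CuBr·SMe2 and opening of bought methyl (2S)-oxirane-2-carboxylate at its CH2 carbon give methyl (2S)-3-(2,6-dimethoxyphenyl)-2-hydroxypropanoate F1. MeMgBr (THF, 0 °C) converts the ester into (2S)-1-(2,6-dimethoxyphenyl)-3-methylbutane-2,3-diol F2. NBS (MeCN, 0 °C) brominates one of the two equivalent activated positions to give (2S)-1-(3-bromo-2,6-dimethoxyphenyl)-3-methylbutane-2,3-diol F3. Heck coupling with butyl vinyl ether (Pd(OAc)2, 1,3-bis(diphenylphosphino)propane, Et3N, ethylene glycol, 120 °C) gives (2S)-1-[3-(1-butoxyethenyl)-2,6-dimethoxyphenyl]-3-methylbutane-2,3-diol F4, which dilute HCl hydrolyses in the same flask to 1-[3-[(2S)-2,3-dihydroxy-3-methylbutyl]-2,4-dimethoxyphenyl]ethanone F5. BCl3 (CH2Cl2, −78 to 0 °C) cleaves only the methyl ether chelated to the ketone and gives 8. The stereocenter is then bought with the glycidate, and its C–O bond is never broken.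

**Step 4 (cyclodehydration).** The β-hydroxy tertiary cation can undergo a pinacol-type hydride shift to the 3-methyl-2-oxobutyl ketone instead of being trapped by the chelated phenol. The fallback replaces the free cation by a dioxolanylium ion, sets out from 8 and comes back at 9. MeC(OMe)3 with pyridinium p-toluenesulfonate turns the diol into the cyclic orthoacetate 1-[2-hydroxy-4-methoxy-3-[[(4S)-2-methoxy-2,5,5-trimethyl-1,3-dioxolan-4-yl]methyl]phenyl]ethanone F6. BF3·OEt2 (CH2Cl2, −40 °C) ionises it, and the phenol opens the dioxolanylium ion at the tertiary carbon to give (3S)-8-acetyl-5-methoxy-2,2-dimethyl-3,4-dihydro-2H-chromen-3-yl acetate F7. K2CO3 in MeOH removes the acetate and gives 9.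

**Step 5 (condensation with the unprotected aldehyde).** The phenoxide of 10 is a poor electrophile, so conversion may stall. The fallback uses a protected aldehyde, sets out from 9 and comes back at 12. Condensation of 9 with bought 4-(methoxymethoxy)benzaldehyde (KOH, EtOH, 25 °C) gives (2E)-1-[(3S)-3-hydroxy-5-methoxy-2,2-dimethyl-3,4-dihydro-2H-chromen-8-yl]-3-[4-(methoxymethoxy)phenyl]prop-2-en-1-one F8. HCl in MeOH (25 °C) removes the methoxymethyl group and gives 12.

## Further compounds

F1 | step 3 | methyl (2S)-3-(2,6-dimethoxyphenyl)-2-hydroxypropanoate | COc1cccc(OC)c1C[C@H](O)C(=O)OC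
F2 | step 3 | (2S)-1-(2,6-dimethoxyphenyl)-3-methylbutane-2,3-diol | COc1cccc(OC)c1C[C@H](O)C(C)(C)O
F3 | step 3 | (2S)-1-(3-bromo-2,6-dimethoxyphenyl)-3-methylbutane-2,3-diol | COc1ccc(Br)c(OC)c1C[C@H](O)C(C)(C)O
F4 | step 3 | (2S)-1-[3-(1-butoxyethenyl)-2,6-dimethoxyphenyl]-3-methylbutane-2,3-diol | CCCCOC(=C)c1ccc(OC)c(C[C@H](O)C(C)(C)O)c1OC
F5 | step 3 | 1-[3-[(2S)-2,3-dihydroxy-3-methylbutyl]-2,4-dimethoxyphenyl]ethanone | CC(=O)c1ccc(OC)c(C[C@H](O)C(C)(C)O)c1OC
F6 | step 4 | 1-[2-hydroxy-4-methoxy-3-[[(4S)-2-methoxy-2,5,5-trimethyl-1,3-dioxolan-4-yl]methyl]phenyl]ethanone (both epimers at the orthoester carbon) | CC(=O)c1ccc(OC)c(C[C@@H]2OC(C)(OC)OC2(C)C)c1O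
F7 | step 4 | (3S)-8-acetyl-5-methoxy-2,2-dimethyl-3,4-dihydro-2H-chromen-3-yl acetate | COc1ccc(C(C)=O)c2c1C[C@H](OC(C)=O)C(C)(C)O2
F8 | step 5 | (2E)-1-[(3S)-3-hydroxy-5-methoxy-2,2-dimethyl-3,4-dihydro-2H-chromen-8-yl]-3-[4-(methoxymethoxy)phenyl]prop-2-en-1-one | COc1ccc(C(=O)/C=C/c2ccc(OCOC)cc2)c2c1C[C@H](O)C(C)(C)O2
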